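**Assumption:** the SMILES is taken as binding, i.e. (1R,6R,8S) with a 4Z double bond (C3 and C6 cis). Germacrane atom numbers (C1–C15) are used for all intermediates.

## Retrosynthetic overview

1. The butenolide is unmasked last from a 2,3,4-trisubstituted furan (singlet oxygen, then reduction at C6); the furan fixes C6 cis to C12, so only the 6,12-olide can form.
2. The ten-membered ring is closed at C5–C6 by an intramolecular copper-mediated Stille-type coupling of a 2-furylstannane with a (Z)-vinyl iodide.
3. The two halves are joined late at C8–C9 by a catalyst-controlled Nozaki–Hiyama allylation of East furaldehyde 25 (C6–C8, C11–C13) with West allyl bromide 13 (C1–C5, C9, C10, C14, C15).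
4. West comes from propargyl alcohol (Z-iodoalkene by anti-carbomagnesiation, C1 by CBS reduction); East comes from 3,4-dibromofuran (two Br/Li exchanges, directed stannylation).
5. Ring order: furan (bought) → ten-membered carbocycle (step 17) → butenolide (steps 18–19).

## West fragment

Step 1
Reactants: 1 prop-2-yn-1-ol
Product: 3 (Z)-3-iodo-2-methylprop-2-en-1-ol, via chelated (Z)-alkenylmagnesium bromide 2 (not isolated)
Conditions: MeMgBr (3 equiv), CuI (10 mol%), Et2O/THF, −10 °C → rt; then I2, −78 → 0 °C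
Reagents that add atoms: methylmagnesium bromide C[Mg]Br; iodine II
Why: Copper-catalysed, alkoxide-directed anti-carbomagnesiation puts the methyl on the inner carbon and magnesium cis to CH2O, and iodinolysis with retention gives the Z-iodide that later becomes the 4Z alkene.

Step 2
Reactants: 3 (Z)-3-iodo-2-methylprop-2-en-1-ol
Product: 4 (Z)-3-bromo-1-iodo-2-methylprop-1-ene
Conditions: CBr4, PPh3, CH2Cl2, 0 °C
Reagents that add atoms: carbon tetrabromide BrC(Br)(Br)Br
Why: Appel bromination of a primary allylic alcohol is neutral and leaves the vinyl iodide geometry untouched.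

Step 3
Reactants: 4 (Z)-3-bromo-1-iodo-2-methylprop-1-ene; 5 N-methoxy-N-methylacetamide
Product: 7 (Z)-5-iodo-N-methoxy-N,4-dimethylpent-4-enamide, via lithium enolate 6 (not isolated)
Conditions: LiN(iPr)2, THF, −78 °C; then 4, −78 → −30 °C
Reagents that add atoms: none
Why: Enolate alkylation (SN2) of the Weinreb acetamide with a reactive allylic bromide forms C2–C3; the amide base does not exchange the vinyl iodide, which has no β-hydrogen to eliminate.

Step 4
Reactants: 7 (Z)-5-iodo-N-methoxy-N,4-dimethylpent-4-enamide; 8 2-bromo-3-(trimethylsilyl)prop-1-ene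
Product: 10 (Z)-7-iodo-6-methyl-2-[(trimethylsilyl)methyl]hepta-1,6-dien-3-one, via alkenylmagnesium bromide 9 (not isolated)
Conditions: 8, Mg, THF, 40 °C; then 7, THF, −78 → 0 °C; cold aq. NH4Cl
Reagents that add atoms: none
Why: Weinreb ketone synthesis; the chelated tetrahedral adduct stops at the ketone, and a Grignard reagent (unlike an organolithium) does not exchange with the vinyl iodide.

Step 5
Reactants: 10 (Z)-7-iodo-6-methyl-2-[(trimethylsilyl)methyl]hepta-1,6-dien-3-one
Product: 11 (3R,6Z)-7-iodo-6-methyl-2-[(trimethylsilyl)methyl]hepta-1,6-dien-3-ol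
Conditions: (S)-2-methyl-CBS-oxazaborolidine (20 mol%), catecholborane, toluene, −78 °C; then MeOH, aq. NaHCO3
Reagents that add atoms: none
Why: Corey–Bakshi–Shibata reduction with the α-substituted alkenyl arm as the large group sets the future C1 as R by reagent control; catecholborane at −78 °C does not hydroborate the alkenes.

Step 6
Reactants: 11 (3R,6Z)-7-iodo-6-methyl-2-[(trimethylsilyl)methyl]hepta-1,6-dien-3-ol
Product: 12 (3R,6Z)-3-(tert-butyldimethylsilyloxy)-7-iodo-6-methyl-2-[(trimethylsilyl)methyl]hepta-1,6-diene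
Conditions: TBSCl, imidazole, DMF, rt
Reagents that add atoms: tert-butyldimethylsilyl chloride CC(C)(C)[Si](C)(C)Cl
Why: Standard silylation; the TBS ether survives every later step until the final fluoride cleavage.

Step 7
Reactants: 12 (3R,6Z)-3-(tert-butyldimethylsilyloxy)-7-iodo-6-methyl-2-[(trimethylsilyl)methyl]hepta-1,6-diene
Product: 13 (3R,6Z)-2-(bromomethyl)-3-(tert-butyldimethylsilyloxy)-7-iodo-6-methylhepta-1,6-diene
Conditions: NBS, propylene oxide, CH2Cl2, −78 °C
Reagents that add atoms: N-bromosuccinimide O=C1CCC(=O)N1Br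
Why: Electrophilic bromodesilylation (SE2′) of the allylsilane, by far the most nucleophilic alkene present, gives the 2-substituted allyl bromide; both allyl termini are CH2, so the transposition is degenerate.

## East fragment

Step 8
Reactants: 14 3,4-dibromofuran
Product: 16 4-bromofuran-3-carbaldehyde, via 3-bromo-4-lithiofuran 15 (not isolated)
Conditions: n-BuLi (1.0 equiv), Et2O, −78 °C; then DMF, −78 °C → rt
Reagents that add atoms: N,N-dimethylformamide CN(C)C=O
Why: Selective mono bromine–lithium exchange at −78 °C followed by formylation installs the future C13 carbon.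

Step 9
Reactants: 16 4-bromofuran-3-carbaldehyde
Product: 17 (4-bromofuran-3-yl)methanol
Conditions: NaBH4, MeOH, 0 °C
Reagents that add atoms: none
Why: Simple borohydride reduction of an aryl aldehyde.

Step 10
Reactants: 17 (4-bromofuran-3-yl)methanol
Product: 18 3-bromo-4-[(tert-butyldimethylsilyloxy)methyl]furan
Conditions: TBSCl, imidazole, DMF, rt
Reagents that add atoms: tert-butyldimethylsilyl chloride CC(C)(C)[Si](C)(C)Cl
Why: The bulky silyl ether survives the two lithiations that follow and does not direct metalation.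

Step 11
Reactants: 18 3-bromo-4-[(tert-butyldimethylsilyloxy)methyl]furan
Product: 20 4-[(tert-butyldimethylsilyloxy)methyl]furan-3-carbaldehyde, via 3-lithiofuran 19 (not isolated)
Conditions: n-BuLi, Et2O, −78 °C, 15 min; then DMF, −78 °C → rt
Reagents that add atoms: N,N-dimethylformamide CN(C)C=O
Why: A second bromine–lithium exchange and formylation install the future C8 carbon; ether solvent and low temperature suppress retro-Brook silyl migration.

Step 12
Reactants: 20 4-[(tert-butyldimethylsilyloxy)methyl]furan-3-carbaldehyde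
Product: 23 4-[(tert-butyldimethylsilyloxy)methyl]-2-(tributylstannyl)furan-3-carbaldehyde, via lithium α-amino alkoxide 21 (not isolated), via C2-lithiated α-amino alkoxide 22 (not isolated)
Conditions: LiN(Me)CH2CH2NMe2 (from the amine and n-BuLi), THF, −78 °C; n-BuLi, −20 °C, 3 h; Bu3SnCl, −78 °C → rt; aq. NH4Cl
Reagents that add atoms: tributyltin chloride CCCC[Sn](Cl)(CCCC)CCCC
Why: Comins' in-situ α-amino alkoxide protects the aldehyde and directs ortho-lithiation to the adjacent furan α-position (future C6), which is then stannylated.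

Step 13
Reactants: 23 4-[(tert-butyldimethylsilyloxy)methyl]-2-(tributylstannyl)furan-3-carbaldehyde
Product: 24 4-(hydroxymethyl)-2-(tributylstannyl)furan-3-carbaldehyde
Conditions: Bu4NF, AcOH, THF, 0 °C
Reagents that add atoms: none
Why: Buffered fluoride desilylation avoids the acid that would protodestannylate the furan; the strained 3,4-fused lactol is expected to be only a minor tautomer.

Step 14
Reactants: 24 4-(hydroxymethyl)-2-(tributylstannyl)furan-3-carbaldehyde
Product: 25 [4-formyl-5-(tributylstannyl)furan-3-yl]methyl acetate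
Conditions: Ac2O, pyridine, DMAP (cat.), CH2Cl2, 0 °C
Reagents that add atoms: acetic anhydride CC(=O)OC(C)=O
Why: Fast acylation of the primary alcohol installs the C13 acetate of the target before the fragments meet.

## Union and endgame

Step 15
Reactants: 13 (3R,6Z)-2-(bromomethyl)-3-(tert-butyldimethylsilyloxy)-7-iodo-6-methylhepta-1,6-diene; 25 [4-formyl-5-(tributylstannyl)furan-3-yl]methyl acetate
Product: 27 [4-[(1S,4R,7Z)-4-(tert-butyldimethylsilyloxy)-1-hydroxy-8-iodo-7-methyl-3-methylideneoct-7-en-1-yl]-5-(tributylstannyl)furan-3-yl]methyl acetate, via trimethylsilyl ether 26 (not isolated)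
Conditions: CrCl2 (10 mol%), chiral tridentate bis(oxazolinyl)carbazole ligand (12 mol%, enantiomer that delivers allyl to the Si face), Mn powder, iPr2NEt, Me3SiCl, THF, rt; then citric acid, MeOH, 0 °C
Reagents that add atoms: none
Why: Catalytic enantioselective Nozaki–Hiyama allylation forms C8–C9 and sets C8 as S by ligand control (Si-face attack); without nickel or palladium the vinyl iodide and the stannane are inert, and both termini of the allylchromium are CH2.

Step 16
Reactants: 27 the (1S)-alcohol from step 15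
Product: 28 [4-[(1S,4R,7Z)-1-acetoxy-4-(tert-butyldimethylsilyloxy)-8-iodo-7-methyl-3-methylideneoct-7-en-1-yl]-5-(tributylstannyl)furan-3-yl]methyl acetate
Conditions: Ac2O, pyridine, DMAP (cat.), CH2Cl2, rt
Reagents that add atoms: acetic anhydride CC(=O)OC(C)=O
Why: Acetylation of the secondary alcohol installs the C8 acetate while the molecule is still a base-stable furan, so no base touches the later butenolide.

Step 17
Reactants: 28 the stannyl iodo diacetate from step 16
Product: 29 (1R,8S,4Z)-8,13-diacetoxy-1-(tert-butyldimethylsilyloxy)-6,12-epoxygermacra-4,6,10(14),11-tetraene (furan fused to the ten-membered ring)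
Conditions: Cu(O2CC4H3S) (copper thiophene-2-carboxylate, 3 equiv), NMP, 0 °C → rt, slow addition to 1 mM
Reagents that add atoms: none
Why: Intramolecular Liebeskind–Allred (copper-mediated Stille-type) coupling closes the ring at C5–C6 with retention of the Z geometry and creates no stereocentre; without palladium, a 6-exo Heck closure onto C10=C14 cannot compete.

Step 18
Reactants: 29 the macrocyclic furan from step 17
Product: 31 (1R,8S,4Z)-8,13-diacetoxy-1-(tert-butyldimethylsilyloxy)-6-hydroxygermacra-4,7(11),10(14)-trien-6,12-olide (C6 hemiketal epimers), via furan endoperoxide 30 (not isolated)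
Conditions: O2, hν, tetraphenylporphyrin (cat.), iPr2NEt, CH2Cl2, −78 °C → rt
Reagents that add atoms: oxygen O=O
Why: Singlet-oxygen [4+2] addition to the furan, then base-induced Kornblum–DeLaMare fragmentation; C12 carries the only peroxide-bearing hydrogen, so it alone becomes the lactone carbonyl.

Step 19
Reactants: 31 the γ-hydroxybutenolide from step 18
Product: 33 (1R,6R,8S,4Z)-8,13-diacetoxy-1-(tert-butyldimethylsilyloxy)germacra-4,7(11),10(14)-trien-6,12-olide, via hydroxy acid 32 (not isolated)
Conditions: NaBH4, CeCl3·7H2O, MeOH/THF, −40 → 0 °C; then aq. citric acid to pH 3, rt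
Reagents that add atoms: none
Why: Luche 1,2-reduction of the ring-opened (Z)-keto carboxylate followed by acid lactonisation; C6 is set by substrate control, with hydride expected to add from the outer face of the macrocycle and place H-6 cis to H-8 (6R), which is the least secure stereochemical call in the route.

Step 20
Reactants: 33 the silyl ether from step 19
Product: 34 8α,13-diacetoxy-1β-hydroxygermacra-4,7(11),10(14)-trien-6α,12-olide
Conditions: HF·pyridine, pyridine, THF, 0 °C → rt
Reagents that add atoms: none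
Why: Buffered acidic fluoride desilylation frees the C1 alcohol and avoids base, which would deprotonate C6 and expel the C13 acetate.

## Compound list

1 | prop-2-yn-1-ol | C#CCO | starting material
2 | (Z)-[3-(bromomagnesiooxy)-2-methylprop-1-en-1-yl]magnesium bromide | C/C(CO[Mg]Br)=C/[Mg]Br | intermediate
3 | (Z)-3-iodo-2-methylprop-2-en-1-ol | OC/C(C)=C\I | intermediate
4 | (Z)-3-bromo-1-iodo-2-methylprop-1-ene | BrC/C(C)=C\I | intermediate
5 | N-methoxy-N-methylacetamide | CC(=O)N(C)OC | starting material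
6 | lithium enolate of N-methoxy-N-methylacetamide | [Li]OC(=C)N(C)OC | intermediate
7 | (Z)-5-iodo-N-methoxy-N,4-dimethylpent-4-enamide | CON(C)C(=O)CC/C(C)=C\I | intermediate
8 | 2-bromo-3-(trimethylsilyl)prop-1-ene | C=C(Br)C[Si](C)(C)C | starting material
9 | [3-(trimethylsilyl)prop-1-en-2-yl]magnesium bromide | C=C([Mg]Br)C[Si](C)(C)C | intermediate
10 | (Z)-7-iodo-6-methyl-2-[(trimethylsilyl)methyl]hepta-1,6-dien-3-one | C=C(C[Si](C)(C)C)C(=O)CC/C(C)=C\I | intermediate
11 | (3R,6Z)-7-iodo-6-methyl-2-[(trimethylsilyl)methyl]hepta-1,6-dien-3-ol | C=C(C[Si](C)(C)C)[C@H](O)CC/C(C)=C\I | intermediate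
12 | (3R,6Z)-3-(tert-butyldimethylsilyloxy)-7-iodo-6-methyl-2-[(trimethylsilyl)methyl]hepta-1,6-diene | C=C(C[Si](C)(C)C)[C@H](O[Si](C)(C)C(C)(C)C)CC/C(C)=C\I | intermediate
13 | (3R,6Z)-2-(bromomethyl)-3-(tert-butyldimethylsilyloxy)-7-iodo-6-methylhepta-1,6-diene | C=C(CBr)[C@H](O[Si](C)(C)C(C)(C)C)CC/C(C)=C\I | intermediate
14 | 3,4-dibromofuran | Brc1cocc1Br | starting material
15 | 3-bromo-4-lithiofuran | [Li]c1cocc1Br | intermediate
16 | 4-bromofuran-3-carbaldehyde | O=Cc1cocc1Br | intermediate
17 | (4-bromofuran-3-yl)methanol | OCc1cocc1Br | intermediate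
18 | 3-bromo-4-[(tert-butyldimethylsilyloxy)methyl]furan | CC(C)(C)[Si](C)(C)OCc1cocc1Br | intermediate
19 | 4-[(tert-butyldimethylsilyloxy)methyl]-3-lithiofuran | [Li]c1cocc1CO[Si](C)(C)C(C)(C)C | intermediate
20 | 4-[(tert-butyldimethylsilyloxy)methyl]furan-3-carbaldehyde | O=Cc1cocc1CO[Si](C)(C)C(C)(C)C | intermediate
21 | lithium α-amino alkoxide from 20 and lithium N,N,N′-trimethylethylenediamide | [Li]OC(N(C)CCN(C)C)c1cocc1CO[Si](C)(C)C(C)(C)C | intermediate
22 | furan-C2-lithiated α-amino alkoxide | [Li]OC(N(C)CCN(C)C)c1c([Li])occ1CO[Si](C)(C)C(C)(C)C | intermediate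
23 | 4-[(tert-butyldimethylsilyloxy)methyl]-2-(tributylstannyl)furan-3-carbaldehyde | O=Cc1c([Sn](CCCC)(CCCC)CCCC)occ1CO[Si](C)(C)C(C)(C)C | intermediate
24 | 4-(hydroxymethyl)-2-(tributylstannyl)furan-3-carbaldehyde | O=Cc1c([Sn](CCCC)(CCCC)CCCC)occ1CO | intermediate
25 | [4-formyl-5-(tributylstannyl)furan-3-yl]methyl acetate | O=Cc1c([Sn](CCCC)(CCCC)CCCC)occ1COC(C)=O | intermediate
26 | trimethylsilyl ether of 27 (8S,1R,4Z) | CC(=O)OCc1coc([Sn](CCCC)(CCCC)CCCC)c1[C@@H](O[Si](C)(C)C)CC(=C)[C@H](O[Si](C)(C)C(C)(C)C)CC/C(C)=C\I | intermediate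
27 | [4-[(1S,4R,7Z)-4-(tert-butyldimethylsilyloxy)-1-hydroxy-8-iodo-7-methyl-3-methylideneoct-7-en-1-yl]-5-(tributylstannyl)furan-3-yl]methyl acetate | CC(=O)OCc1coc([Sn](CCCC)(CCCC)CCCC)c1[C@@H](O)CC(=C)[C@H](O[Si](C)(C)C(C)(C)C)CC/C(C)=C\I | intermediate
28 | [4-[(1S,4R,7Z)-1-acetoxy-4-(tert-butyldimethylsilyloxy)-8-iodo-7-methyl-3-methylideneoct-7-en-1-yl]-5-(tributylstannyl)furan-3-yl]methyl acetate | CC(=O)OCc1coc([Sn](CCCC)(CCCC)CCCC)c1[C@@H](OC(C)=O)CC(=C)[C@H](O[Si](C)(C)C(C)(C)C)CC/C(C)=C\I | intermediate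
29 | (1R,8S,4Z)-8,13-diacetoxy-1-(tert-butyldimethylsilyloxy)-6,12-epoxygermacra-4,6,10(14),11-tetraene | C=C1C[C@H](OC(C)=O)c2c(COC(C)=O)coc2/C=C(/C)CC[C@H]1O[Si](C)(C)C(C)(C)C | intermediate
30 | 6,12-endoperoxide of furan 29 (bridgehead configuration not defined) | C=C1C[C@H](OC(C)=O)C2=C(COC(C)=O)C3OOC2(O3)/C=C(/C)CC[C@H]1O[Si](C)(C)C(C)(C)C | intermediate
31 | (1R,8S,4Z)-8,13-diacetoxy-1-(tert-butyldimethylsilyloxy)-6-hydroxygermacra-4,7(11),10(14)-trien-6,12-olide (C6 epimers) | C=C1C[C@H](OC(C)=O)C2=C(COC(C)=O)C(=O)OC2(O)/C=C(/C)CC[C@H]1O[Si](C)(C)C(C)(C)C | intermediate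
32 | (1R,6R,8S,4Z)-8,13-diacetoxy-1-(tert-butyldimethylsilyloxy)-6-hydroxygermacra-4,7(11),10(14)-trien-12-oic acid (C6 cis to CO2H) | C=C1C[C@H](OC(C)=O)/C(=C(\COC(C)=O)C(O)=O)[C@H](O)/C=C(/C)CC[C@H]1O[Si](C)(C)C(C)(C)C | intermediate
33 | (1R,6R,8S,4Z)-8,13-diacetoxy-1-(tert-butyldimethylsilyloxy)germacra-4,7(11),10(14)-trien-6,12-olide | C=C1C[C@H](OC(C)=O)C2=C(COC(C)=O)C(=O)O[C@@H]2/C=C(/C)CC[C@H]1O[Si](C)(C)C(C)(C)C | intermediate
34 | 8α,13-diacetoxy-1β-hydroxygermacra-4,7(11),10(14)-trien-6α,12-olide | C=C1C[C@H](OC(C)=O)C2=C(COC(C)=O)C(=O)O[C@@H]2/C=C(/C)CC[C@H]1O | target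

## Step count

Total steps: 20 (West 1–7, East 8–14, common 15–20).
Longest linear sequence: 13 steps (either branch plus steps 15–20), i.e. 13/20 = 0.65 of the total.

## Three steps most likely to fail, with fallbacks

**Step 15 (enantio- and chemoselective allylation).** The aldehyde is flanked by two ortho substituents and the allyl partner is complex, so ligand control may be incomplete. The fallback sets out from 13 and 25 and comes back at 27. An indium-mediated Barbier allylation (In powder, THF/H2O) joins the fragments without stereocontrol to give the C8-epimeric alcohols F1. Dess–Martin oxidation gives the 3-furyl ketone F2. Corey–Bakshi–Shibata reduction with (R)-2-methyl-CBS-oxazaborolidine and catecholborane (furyl as the large group) then returns (8S)-27 by reagent control.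

**Step 17 (ten-membered ring closure at C5–C6).** Cyclodimerisation or protodestannylation may win over closure of the strained ring. The fallback sets out from 12 and 25 and comes back at 29, with the order of the two bond formations inverted. An intermolecular Stille coupling of stannane 25 with vinyl iodide 12 (Pd(PPh3)4, CuI, CsF, DMF) gives the dienyl furaldehyde F3. The ring is then closed at C8–C9 by an intramolecular Hosomi–Sakurai allylation of the aldehyde by the allylsilane (BF3·OEt2, CH2Cl2, −78 °C, high dilution) to the macrocyclic alcohol F4. Here C8 is set under macrocyclic control. Acetylation (Ac2O, pyridine, DMAP) gives 29.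

**Step 19 (configuration at C6).** The facial selectivity of the hydride addition rests on the macrocycle conformation and is not secured by a reagent. The fallback sets out from 31 and comes back at 33. Me3SiCHN2 (toluene/MeOH) traps the open form of 31 as the methyl keto ester F5. A reagent-controlled Corey–Bakshi–Shibata reduction then gives the hydroxy ester F6; (S)-2-methyl-CBS-oxazaborolidine with catecholborane at −78 °C is the first choice if the fully substituted C7 arm acts as the large group, otherwise its enantiomer. F6 lactonises on mild acid treatment (PPTS, CH2Cl2) with loss of methanol to give 33.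

## Further compounds

F1 | step 15 | C8-epimeric mixture of alcohol 27, (1RS,4R,7Z) | CC(=O)OCc1coc([Sn](CCCC)(CCCC)CCCC)c1C(O)CC(=C)[C@H](O[Si](C)(C)C(C)(C)C)CC/C(C)=C\I
F2 | step 15 | [4-[(4R,7Z)-4-(tert-butyldimethylsilyloxy)-8-iodo-7-methyl-3-methylideneoct-7-enoyl]-5-(tributylstannyl)furan-3-yl]methyl acetate | CC(=O)OCc1coc([Sn](CCCC)(CCCC)CCCC)c1C(=O)CC(=C)[C@H](O[Si](C)(C)C(C)(C)C)CC/C(C)=C\I
F3 | step 17 | [5-[(1Z,5R)-5-(tert-butyldimethylsilyloxy)-2-methyl-6-[(trimethylsilyl)methyl]hepta-1,6-dien-1-yl]-4-formylfuran-3-yl]methyl acetate | CC(=O)OCc1coc(/C=C(/C)CC[C@@H](O[Si](C)(C)C(C)(C)C)C(=C)C[Si](C)(C)C)c1C=O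
F4 | step 17 | (1R,8S,4Z)-13-acetoxy-1-(tert-butyldimethylsilyloxy)-8-hydroxy-6,12-epoxygermacra-4,6,10(14),11-tetraene | C=C1C[C@H](O)c2c(COC(C)=O)coc2/C=C(/C)CC[C@H]1O[Si](C)(C)C(C)(C)C
F5 | step 19 | methyl (1R,8S,4Z)-8,13-diacetoxy-1-(tert-butyldimethylsilyloxy)-6-oxogermacra-4,7(11),10(14)-trien-12-oate (C6 cis to CO2Me) | C=C1C[C@H](OC(C)=O)/C(=C(\COC(C)=O)C(=O)OC)C(=O)/C=C(/C)CC[C@H]1O[Si](C)(C)C(C)(C)C
F6 | step 19 | methyl (1R,6R,8S,4Z)-8,13-diacetoxy-1-(tert-butyldimethylsilyloxy)-6-hydroxygermacra-4,7(11),10(14)-trien-12-oate | C=C1C[C@H](OC(C)=O)/C(=C(\COC(C)=O)C(=O)OC)[C@H](O)/C=C(/C)CC[C@H]1O[Si](C)(C)C(C)(C)C
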